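# Proposed synthesis of (2R,3R)-2-(2,3-dihydroxy-4-methoxyphenyl)-5,6-dihydroxy-3,7-dimethoxy-2,3-dihydro-4H-chromen-4-one (CNP0075602.1)

## Analysis of the target

The target 17 is a dihydroflavonol 3-O-methyl ether. It is a 2,3-dihydro-4H-chromen-4-one whose ring A carries hydroxyl groups at C5 and C6 and a methoxy group at C7, whose ring B (on C2) is a 2,3-dihydroxy-4-methoxyphenyl group, and whose C3 carries a methoxy group. The two stereocentres C2 (R) and C3 (R) are adjacent, and the aryl and methoxy groups lie trans on ring C, both equatorial in the half-chair. The molecule is a β-aryloxy ketone, so an enolate at C3 can expel the O1 phenoxide (retro-oxa-Michael), which opens ring C and scrambles both centres. The C2–O1 bond is also benzylic to a ring with ortho and para oxygen donors and can ionise under acid. The catechol of ring B and the 5,6-dihydroxy unit of ring A are oxidation-prone, and C2–C3 can be dehydrogenated to the flavonol, so the free phenols should appear only in the last step. The synthesis is hard for three reasons: C2 must be set absolutely at a carbon that racemises easily, C3 must be oxygenated trans to it and methylated without base, and four phenolic hydroxyls must be told apart from two aryl methyl ethers and one alkyl methyl ether. The strategy rests on one feature: ring C joins O1 and C4, the phenol oxygen and the aryl carbonyl carbon of a salicyl unit on ring A, through only C2 and C3, which are the β- and α-carbons of a ring B cinnamyl unit. A ring A salicylaldehyde and a ring B cinnamaldehyde therefore contain every atom of ring C.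

## Retrosynthetic reasoning

**17 from 15 (protecting-group O–C bonds).** The four phenols are masked as three benzyl ethers (O6, O2', O3') and one methyl ether (O5). O5 is the only oxygen peri to the C4 carbonyl, so a boron halide bound to the ketone reaches its methyl group through a six-membered chelate and removes it while the 7-, 4'- and 3-methoxy groups stay. This choice lets ring A come from the symmetrical 2,6-dimethoxyphenol pattern of syringaldehyde 1, so the two oxygens flanking O6 never have to be differentiated on the ring. The forward step has to cleave the benzyl ethers at low temperature, pass through 16, and then cleave the chelated methyl ether.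

**15 from 14 (the O–CH3 bond at C3).** With every phenol protected, the C3 hydroxyl is the only OH in 14, so methylation is unambiguous. Because 14 is a β-aryloxy ketone, the forward reaction must use an electrophilic methyl donor and a non-nucleophilic proton scavenger, and no enolate may form.

**14 from 13 (oxidation level at C4).** The C4 carbinol of cis-diol 13 is benzylic to a ring with three oxygen donors ortho and para to C4a, and the C3 carbinol is unactivated. A hydride-abstracting quinone should therefore oxidise C4 only. A heterogeneous manganese oxidant, the usual choice for benzylic alcohols, is not used because such oxidants also cleave cis-1,2-diols that carry a benzylic carbinol. C3 is not touched, so its configuration carries over.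

**13 from 12 (C3–O and C4–O bonds).** Both oxygens are added in one step across the C3=C4 alkene of flavene 12 by osmium-catalysed syn-dihydroxylation. The C2 aryl group blocks one face, so the oxygens arrive anti to it; this is how C2 controls C3. The C4 centre is transient.

**12 from 11 (the C3–CHO bond).** The formyl group on C3 is not in the target. It is needed only to make the ring-forming step possible and is excised by rhodium-mediated decarbonylation, which leaves the alkene where it is.

**11 from 5 and 9 (O1–C2 and C3–C4).** These two bonds are the only links between the two aromatic halves, so cutting both gives two aldehydes of similar size and a convergent route. Cutting at C2–C1' or C4–C4a instead would need aryl–carbon bond formation on hindered, electron-rich rings and would give no catalytic handle on C2. The forward reaction has to add the phenol oxygen of 5 to the β-carbon of enal 9 enantioselectively, then close ring C by an intramolecular aldol reaction through adduct 10 and dehydrate.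

**5 from 1.** The formyl C–C bond of 5 is made by ortho-formylation of phenol 4, whose two ortho positions are equivalent, so only one salicylaldehyde can form. Phenol 4 comes from aldehyde 2 by exchange of the formyl carbon for oxygen through formate 3, and 2 comes from 1 by benzylation. Compound 1 already has the three contiguous oxygens in the right pattern.

**9 from 6 and 8.** The Cα=Cβ bond of 9 is made by Wittig homologation of aldehyde 7 with ylide 8, and 7 is the bis-benzyl ether of commercial 6, which already carries the ring B oxygen pattern.

## Alternatives that were turned down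

**Alternative 1: aryne insertion into the C–O bond of a chiral acid.**
- Disconnection: O1–C8a and C4–C4a are cut on ring A. Ring A arrives as an aryne across C4a and C8a, and the C2–C3–C4 chain arrives as an enantiopure 3-aryl-2-methoxy-3-silyloxypropanoic acid with both stereocentres and the 3-methoxy group in place.
- Forward key step: a fluoride source unmasks the aryne, the carboxylate oxygen adds to C8a, and the aryl anion at C4a is acylated by the neighbouring carbonyl. This gives the ortho-hydroxyaryl ketone (2R,3S)-1-[2,3-bis(benzyloxy)-6-hydroxy-4-methoxyphenyl]-3-[2,3-bis(benzyloxy)-4-methoxyphenyl]-2-methoxy-3-(triisopropylsilyloxy)propan-1-one A1. Ring C would then be closed by desilylation and displacement at the benzylic carbinol with inversion.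
- For: both stereocentres are made in acyclic chemistry before ring A is attached, and no carbon is sacrificed. The C5 oxygen directs the carboxylate to the remote aryne carbon, which is the correct one. Ring A is fully benzylated, so the end game is a neutral hydrogenolysis; on this point it is stronger than the chosen route, which needs a chelation-controlled demethylation.
- Against: the aryne precursor, a silyl aryl triflate on a ring with three oxygen substituents, needs a long linear preparation. The key step makes no ring and no stereocentre. The aryl anion must be acylated by a hindered, α,β-branched acyl group faster than it is protonated. A1 is a β-silyloxy ketone with an acidic α-hydrogen under fluoride, so elimination or epimerisation at the future C3 is likely. The later ring closure needs clean inversion at a carbinol flanked by an ortho,para-dioxygenated ring, where ionisation competes.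
- Comparison: the chosen strategy offers ring C and C2 in one catalytic step from two aldehydes that are each two or three steps from commercial material.

**Alternative 2: ketene–aldehyde cycloaddition to a sacrificial cis-β-lactone.**
- Disconnection: C2–C3 is cut. C3 with its methoxy group and C4 come from a methoxy-substituted ketene, C2 comes from aldehyde 7, and a lactone oxygen temporarily ties C4 to the C2 oxygen.
- Forward key step: the ketene, made in the flask from its acid chloride, is taken up by a silylated cinchona alkaloid as an acylammonium enolate, which adds to the lithium-activated aldehyde 7 and lactonises to (3R,4S)-4-[2,3-bis(benzyloxy)-4-methoxyphenyl]-3-methoxyoxetan-2-one A2. Ring A would then be acylated at C4a by the lactone, and ring C closed at C2 with inversion to turn cis into trans.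
- For: both stereocentres and the 3-methoxy group come from one catalytic step, with no sacrificial carbon and no late oxidation or methylation. In stereocentre economy it is stronger than the chosen route, which sets only C2 in its key step.
- Against: an oxygen-substituted ketene and a donor-deactivated aryl aldehyde are a poor pairing for this catalysis. A2 has its C4–O bond benzylic to an ortho,para-dioxygenated ring and should ionise, epimerise or lose carbon dioxide easily. A hindered, fully substituted ring A nucleophile must attack the acyl carbon and not the benzylic C4. The ring closure again needs inversion at the same labile centre.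
- Comparison: the chosen strategy forms the C2–O1 bond directly in the correct configuration by an addition, so no inversion at the benzylic carbon is ever needed, and it closes ring C in the key step.

**Alternative 3: polyketide-type Claisen folding of a masked tetraketide.**
- Disconnection: ring A itself is cut at C4a–C5 and is built from a linear poly-carbonyl chain held as a 4-methoxy-2-pyrone that carries the ring B cinnamoyl unit.
- Forward key step: a magnesium alkoxide opens the pyrone to the enol-ether triketo ester, and the methylene between the two ketones attacks the ester carbon. This closes ring A and gives (E)-3-[2,3-bis(benzyloxy)-4-methoxyphenyl]-1-(2,6-dihydroxy-4-methoxyphenyl)prop-2-en-1-one A3.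
- For: the sequence is biomimetic, the enol ether becomes the 7-methoxy group automatically, and the C5 hydroxyl is delivered free. On that last point it is stronger than the chosen route, which must demethylate at the end.
- Against: A3 has no oxygen at C6, and late hydroxylation of a phloroglucinol-type ring cannot be steered between C6 and C8. The key step sets no stereocentre. A chalcone with two ortho hydroxyls cyclises spontaneously and reversibly to a racemic flavanone, which undermines any later asymmetric installation of C2 and C3. The step also builds an aromatic ring that can be bought fully oxygenated as 1.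
- Comparison: the chosen strategy starts from the correct ring A oxygenation and spends its key step on ring C and on C2.

Key step: step 6

Assumption: the (S)-configured catalyst is taken to shield the Re face of the β-carbon of its E,s-trans iminium ion, as in other conjugate additions with this catalyst class, which leads to the (2R)-aldehyde 11; if the sense proved opposite, the (R)-catalyst would be used with no other change.

Remark on descriptors: the spatial arrangement at C2 is the same from 10 to 17; the changes between R and S at C2 in 10 and 12 come only from CIP priorities.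

## Route

Step 1
Reactants: 1 syringaldehyde (4-hydroxy-3,5-dimethoxybenzaldehyde)
Product: 2 4-(benzyloxy)-3,5-dimethoxybenzaldehyde
Conditions: BnBr, K2CO3, DMF, 60 °C
Reagents that add atoms: benzyl bromide, BrCc1ccccc1
Why: Williamson etherification of the only phenol in 1; the para formyl group makes the phenoxide easy to form and nothing else in the molecule is alkylated.

Step 2
Reactants: 2 4-(benzyloxy)-3,5-dimethoxybenzaldehyde
Product: 4 4-(benzyloxy)-3,5-dimethoxyphenol, via aryl formate 3 (not isolated)
Conditions: mCPBA, CH2Cl2, 0 °C → rt; aq. NaHCO3 wash; then K2CO3 (cat.), MeOH, rt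
Reagents that add atoms: 3-chloroperoxybenzoic acid, OOC(=O)c1cccc(Cl)c1
Why: Dakin-type Baeyer–Villiger oxidation with a peracid, chosen because the classical alkaline peroxide Dakin reaction needs a free ortho or para hydroxyl; the aryl group with three oxygen donors migrates in preference to hydride, and the formate 3 is methanolysed to the phenol.

Step 3
Reactants: 4 4-(benzyloxy)-3,5-dimethoxyphenol
Product: 5 3-(benzyloxy)-6-hydroxy-2,4-dimethoxybenzaldehyde
Conditions: MgCl2, Et3N, (CH2O)n, MeCN, 80 °C; then 1 M HCl
Reagents that add atoms: paraformaldehyde (as formaldehyde), C=O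
Why: Casnati–Skattebøl ortho-formylation, in which the magnesium phenoxide delivers formaldehyde to the ortho carbon and a second formaldehyde accepts hydride from the benzylic alkoxide; the two ortho positions of 4 are equivalent, so a single salicylaldehyde should form.

Step 4
Reactants: 6 2,3-dihydroxy-4-methoxybenzaldehyde
Product: 7 2,3-bis(benzyloxy)-4-methoxybenzaldehyde
Conditions: BnBr (2.5 equiv), K2CO3, DMF, 70 °C
Reagents that add atoms: benzyl bromide, BrCc1ccccc1
Why: Double Williamson etherification; warm DMF and excess halide are used so that the hydrogen-bonded 2-hydroxyl is alkylated as well as the 3-hydroxyl.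

Step 5
Reactants: 7 2,3-bis(benzyloxy)-4-methoxybenzaldehyde; 8 (triphenylphosphoranylidene)acetaldehyde
Product: 9 (E)-3-[2,3-bis(benzyloxy)-4-methoxyphenyl]prop-2-enal
Conditions: toluene, 90 °C
Reagents that add atoms: none
Why: Wittig two-carbon homologation with a stabilised ylide, which gives the E-enal; only a small excess of 8 is used so that the product enal is not homologated a second time.

Step 6
Reactants: 5 3-(benzyloxy)-6-hydroxy-2,4-dimethoxybenzaldehyde; 9 (E)-3-[2,3-bis(benzyloxy)-4-methoxyphenyl]prop-2-enal
Product: 11 (2R)-6-(benzyloxy)-2-[2,3-bis(benzyloxy)-4-methoxyphenyl]-5,7-dimethoxy-2H-chromene-3-carbaldehyde, via 4-hydroxychromane-3-carbaldehyde aldol adduct 10 (not isolated)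
Conditions: (S)-2-[diphenyl(triethylsilyloxy)methyl]pyrrolidine (20 mol%), 2-nitrobenzoic acid (20 mol%), 4 Å MS, toluene, 0 °C → rt, dark
Reagents that add atoms: none
Why: The secondary amine condenses with enal 9 to an E-configured, s-trans iminium ion whose Re face at the β-carbon is covered by the CPh2OSiEt3 group, so the phenol oxygen of 5 adds to the Si face, forms O1–C2 and fixes C2 as R. The resulting enamine sits ortho to the formyl group of ring A and closes ring C by a 6-(enolexo)-exo-trig aldol addition that forms C3–C4 and gives adduct 10; its C3 and C4 configurations do not matter, because acid-assisted dehydration and hydrolysis of the unsaturated iminium ion then release 11 and the catalyst. The closest known reaction type is the diarylprolinol silyl ether catalysed domino oxa-Michael–aldol condensation of salicylaldehydes with cinnamaldehydes, of which this is a more electron-rich and more hindered case. C2 is the only stereocentre that survives and it is under catalyst control alone, since neither substrate has a stereocentre. The step needs enantioface selectivity in a reversible oxa-Michael addition, so ring closure and dehydration must outrun the retro-addition. The substrate helps in two ways: the enamine and the aldehyde are held ortho on ring A, which makes the aldol step intramolecular, and dehydration gives an enal conjugated to three oxygen donors of ring A, which is a poor partner for renewed iminium formation. The acid co-catalyst speeds iminium formation and dehydration, and molecular sieves and darkness guard against loss of the silyl group and photochemical opening of the chromene.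

Step 7
Reactants: 11 (2R)-6-(benzyloxy)-2-[2,3-bis(benzyloxy)-4-methoxyphenyl]-5,7-dimethoxy-2H-chromene-3-carbaldehyde
Product: 12 (2S)-6-(benzyloxy)-2-[2,3-bis(benzyloxy)-4-methoxyphenyl]-5,7-dimethoxy-2H-chromene
Conditions: RhCl(PPh3)3 (1.1 equiv), toluene, 90 °C, dark
Reagents that add atoms: none
Why: Tsuji–Wilkinson decarbonylation: the formyl C–H bond adds oxidatively to monovalent rhodium, carbon monoxide is extruded from the alkenoyl ligand onto the metal, and C–H reductive elimination leaves the C3=C4 alkene in place; C2 is not involved.

Step 8
Reactants: 12 (2S)-6-(benzyloxy)-2-[2,3-bis(benzyloxy)-4-methoxyphenyl]-5,7-dimethoxy-2H-chromene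
Product: 13 (2R,3S,4S)-6-(benzyloxy)-2-[2,3-bis(benzyloxy)-4-methoxyphenyl]-5,7-dimethoxy-3,4-dihydro-2H-chromene-3,4-diol
Conditions: OsO4 (3 mol%), NMO (1.5 equiv), acetone–H2O, 0 °C → rt
Reagents that add atoms: N-methylmorpholine N-oxide, C[N+]1([O-])CCOCC1; water, O
Why: Upjohn syn-dihydroxylation of the cis-disubstituted styrenic alkene; OsO4 adds to the face anti to the C2 aryl group, which sets the C3 oxygen trans to the aryl group (2,3-trans, 3,4-cis). The C4 centre formed here is removed in the next step.

Step 9
Reactants: 13 (2R,3S,4S)-6-(benzyloxy)-2-[2,3-bis(benzyloxy)-4-methoxyphenyl]-5,7-dimethoxy-3,4-dihydro-2H-chromene-3,4-diol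
Product: 14 (2R,3R)-6-(benzyloxy)-2-[2,3-bis(benzyloxy)-4-methoxyphenyl]-3-hydroxy-5,7-dimethoxy-2,3-dihydro-4H-chromen-4-one
Conditions: DDQ (1.2 equiv), 1,4-dioxane, rt
Reagents that add atoms: none
Why: Quinone dehydrogenation of an electron-rich benzylic alcohol: DDQ abstracts hydride from C4, where the cation is stabilised by O1, the 5- and 7-methoxy groups and the carbinol oxygen, while the unactivated C3 carbinol is left alone. DDQ replaces MnO2 here because activated MnO2 cleaves benzylic cis-1,2-diols.

Step 10
Reactants: 14 (2R,3R)-6-(benzyloxy)-2-[2,3-bis(benzyloxy)-4-methoxyphenyl]-3-hydroxy-5,7-dimethoxy-2,3-dihydro-4H-chromen-4-one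
Product: 15 (2R,3R)-6-(benzyloxy)-2-[2,3-bis(benzyloxy)-4-methoxyphenyl]-3,5,7-trimethoxy-2,3-dihydro-4H-chromen-4-one
Conditions: Me3OBF4 (3 equiv), 1,8-bis(dimethylamino)naphthalene (3.5 equiv), 4 Å MS, CH2Cl2, 0 °C → rt
Reagents that add atoms: trimethyloxonium tetrafluoroborate, C[O+](C)C.F[B-](F)(F)F
Why: O-Methylation with Meerwein's salt and a hindered, non-nucleophilic proton scavenger; the neutral hydroxyl is alkylated directly and no enolate forms, so the β-aryloxy ketone should neither ring-open nor epimerise. The C3 hydroxyl is the only OH in 14.

Step 11
Reactants: 15 (2R,3R)-6-(benzyloxy)-2-[2,3-bis(benzyloxy)-4-methoxyphenyl]-3,5,7-trimethoxy-2,3-dihydro-4H-chromen-4-one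
Product: 17 (2R,3R)-2-(2,3-dihydroxy-4-methoxyphenyl)-5,6-dihydroxy-3,7-dimethoxy-2,3-dihydro-4H-chromen-4-one, via 5-O-methyl triphenol 16 (not isolated)
Conditions: BCl3 (8 equiv), C6HMe5 (6 equiv), CH2Cl2, −78 °C → 0 °C; MeOH quench, aq. work-up under Ar
Reagents that add atoms: none
Why: Lewis acid ether cleavage in two stages in one flask: at −78 °C BCl3 cleaves the three aryl benzyl ethers, with pentamethylbenzene trapping the benzyl cations, to give 16 as its boron esters. On warming, boron bound to the C4 carbonyl reaches the peri 5-methoxy group through a six-membered chelate and chloride removes that methyl group only, while the 7-, 4'- and 3-methoxy groups have no such chelate to a carbonyl-bound boron.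

## Compound list

1 | syringaldehyde (4-hydroxy-3,5-dimethoxybenzaldehyde) | COc1cc(C=O)cc(OC)c1O | starting material
2 | 4-(benzyloxy)-3,5-dimethoxybenzaldehyde | COc1cc(C=O)cc(OC)c1OCc1ccccc1 | intermediate
3 | 4-(benzyloxy)-3,5-dimethoxyphenyl formate | COc1cc(OC=O)cc(OC)c1OCc1ccccc1 | intermediate (not isolated)
4 | 4-(benzyloxy)-3,5-dimethoxyphenol | COc1cc(O)cc(OC)c1OCc1ccccc1 | intermediate
5 | 3-(benzyloxy)-6-hydroxy-2,4-dimethoxybenzaldehyde | COc1cc(O)c(C=O)c(OC)c1OCc1ccccc1 | intermediate
6 | 2,3-dihydroxy-4-methoxybenzaldehyde | COc1ccc(C=O)c(O)c1O | starting material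
7 | 2,3-bis(benzyloxy)-4-methoxybenzaldehyde | COc1ccc(C=O)c(OCc2ccccc2)c1OCc1ccccc1 | intermediate
8 | (triphenylphosphoranylidene)acetaldehyde | O=CC=P(c1ccccc1)(c1ccccc1)c1ccccc1 | starting material
9 | (E)-3-[2,3-bis(benzyloxy)-4-methoxyphenyl]prop-2-enal | COc1ccc(/C=C/C=O)c(OCc2ccccc2)c1OCc1ccccc1 | intermediate
10 | (2S)-6-(benzyloxy)-2-[2,3-bis(benzyloxy)-4-methoxyphenyl]-4-hydroxy-5,7-dimethoxy-3,4-dihydro-2H-chromene-3-carbaldehyde (C3 and C4 not defined) | COc1ccc([C@H]2Oc3cc(OC)c(OCc4ccccc4)c(OC)c3C(O)C2C=O)c(OCc2ccccc2)c1OCc1ccccc1 | intermediate (not isolated)
11 | (2R)-6-(benzyloxy)-2-[2,3-bis(benzyloxy)-4-methoxyphenyl]-5,7-dimethoxy-2H-chromene-3-carbaldehyde | COc1ccc([C@H]2Oc3cc(OC)c(OCc4ccccc4)c(OC)c3C=C2C=O)c(OCc2ccccc2)c1OCc1ccccc1 | intermediate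
12 | (2S)-6-(benzyloxy)-2-[2,3-bis(benzyloxy)-4-methoxyphenyl]-5,7-dimethoxy-2H-chromene | COc1ccc([C@H]2Oc3cc(OC)c(OCc4ccccc4)c(OC)c3C=C2)c(OCc2ccccc2)c1OCc1ccccc1 | intermediate
13 | (2R,3S,4S)-6-(benzyloxy)-2-[2,3-bis(benzyloxy)-4-methoxyphenyl]-5,7-dimethoxy-3,4-dihydro-2H-chromene-3,4-diol | COc1ccc([C@H]2Oc3cc(OC)c(OCc4ccccc4)c(OC)c3[C@H](O)[C@@H]2O)c(OCc2ccccc2)c1OCc1ccccc1 | intermediate
14 | (2R,3R)-6-(benzyloxy)-2-[2,3-bis(benzyloxy)-4-methoxyphenyl]-3-hydroxy-5,7-dimethoxy-2,3-dihydro-4H-chromen-4-one | COc1ccc([C@H]2Oc3cc(OC)c(OCc4ccccc4)c(OC)c3C(=O)[C@@H]2O)c(OCc2ccccc2)c1OCc1ccccc1 | intermediate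
15 | (2R,3R)-6-(benzyloxy)-2-[2,3-bis(benzyloxy)-4-methoxyphenyl]-3,5,7-trimethoxy-2,3-dihydro-4H-chromen-4-one | COc1ccc([C@H]2Oc3cc(OC)c(OCc4ccccc4)c(OC)c3C(=O)[C@@H]2OC)c(OCc2ccccc2)c1OCc1ccccc1 | intermediate
16 | (2R,3R)-2-(2,3-dihydroxy-4-methoxyphenyl)-6-hydroxy-3,5,7-trimethoxy-2,3-dihydro-4H-chromen-4-one (held in the flask as its boron esters) | COc1ccc([C@H]2Oc3cc(OC)c(O)c(OC)c3C(=O)[C@@H]2OC)c(O)c1O | intermediate (not isolated)
17 | (2R,3R)-2-(2,3-dihydroxy-4-methoxyphenyl)-5,6-dihydroxy-3,7-dimethoxy-2,3-dihydro-4H-chromen-4-one | COc1ccc([C@H]2Oc3cc(OC)c(O)c(O)c3C(=O)[C@@H]2OC)c(O)c1O | target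

## Step count and least certain steps

Total: 11 steps. Longest linear sequence: 9 steps (steps 1–3 and 6–11, from 1 to 17). The ring B branch (steps 4 and 5) joins at step 6.

**Step 6 (key step).** The aldehyde of 5 has two ortho substituents and is deactivated by three oxygen donors, so the aldol closure may be slow. The oxa-Michael adduct would then revert, which erodes the enantioselectivity and the conversion. The ortho benzyloxy group of 9 may also hinder the approach to the β-carbon. The fallback sets out from 5 and 9 and comes back at 11. The two aldehydes are condensed without a chiral catalyst (pyrrolidine and benzoic acid, or K2CO3 in warm 1,4-dioxane), where reversibility of the first step no longer matters, to give racemic 6-(benzyloxy)-2-[2,3-bis(benzyloxy)-4-methoxyphenyl]-5,7-dimethoxy-2H-chromene-3-carbaldehyde F1. Its enantiomers are separated by preparative chromatography on a cellulose tris(3,5-dimethylphenylcarbamate) stationary phase, and the (2R) enantiomer is 11.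

**Step 7.** At the temperature that the hindered enal may need, the 2H-chromene can racemise at C2 by thermal electrocyclic ring opening to the ortho-quinone methide. A rhodium hydride may also move the alkene into conjugation with O1. The fallback sets out from 11 and comes back at 12 without heating. Pinnick oxidation (NaClO2, NaH2PO4, 2-methylbut-2-ene, t-BuOH–H2O) gives (2R)-6-(benzyloxy)-2-[2,3-bis(benzyloxy)-4-methoxyphenyl]-5,7-dimethoxy-2H-chromene-3-carboxylic acid F2. Coupling with N-hydroxypyridine-2-thione and a carbodiimide gives its 2-thioxopyridin-1(2H)-yl ester F3. Barton reductive decarboxylation under visible light with tert-butyl thiol near room temperature then gives 12, the alkenyl radical at C3 taking hydrogen from the thiol.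

**Step 9.** In the preferred half-chair the C4 hydroxyl is pseudo-axial, pushed there by the peri 5-methoxy group, so the C4–H bond lies near the plane of ring A and hydride abstraction may be slow. Competing hydride abstraction at C2, over-oxidation to the flavonol, and acid-promoted ionisation of the C4 hydroxyl by the hydroquinone by-product are the likely side processes. The fallback sets out from 12 and comes back at 14. Epoxidation with dimethyldioxirane in acetone at low temperature, anti to the aryl group, gives (2R,3S,4S)-6-(benzyloxy)-2-[2,3-bis(benzyloxy)-4-methoxyphenyl]-3,4-epoxy-5,7-dimethoxy-3,4-dihydro-2H-chromene F4. Kornblum-type oxidative opening follows: DMSO opens the epoxide at the benzylic C4 and Et3N collapses the alkoxysulfonium ion to the ketone. The C3–O bond is never broken, so 14 results with the 2,3-trans arrangement.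

**Step 10.** The hydroxyl of the α-ketol is hindered and hydrogen-bonded, so methylation may be incomplete. Any enolisation would open ring C by β-elimination of the phenoxide or epimerise C3. The fallback sets out from 13 and comes back at 15 by reversing the order of methylation and oxidation. The cis-diol is converted with Bu2SnO into its stannylene acetal and alkylated with MeI and CsF in DMF. In cis-1,2-diols on six-membered rings this alkylation goes to the equatorial oxygen, here O3, since O4 is pseudo-axial and shielded by the peri methoxy group. The product is (2R,3S,4S)-6-(benzyloxy)-2-[2,3-bis(benzyloxy)-4-methoxyphenyl]-3,5,7-trimethoxy-3,4-dihydro-2H-chromen-4-ol F5. Dess–Martin oxidation of the remaining benzylic alcohol gives 15.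

**Step 11.** Over-demethylation is the main danger: the alkyl 3-methoxy group can be cleaved through a five-membered chelate, and the 7- and 4'-methoxy groups lie next to boron-bound phenoxides. Lewis acid ionisation of the benzylic C2–O1 bond, with epimerisation at C2, and benzylation of C8 are further risks. The fallback sets out from 15 and comes back at 17 by separating the two tasks. MgI2·OEt2 in toluene removes only the methyl ether that chelates with the ketone and gives (2R,3R)-6-(benzyloxy)-2-[2,3-bis(benzyloxy)-4-methoxyphenyl]-5-hydroxy-3,7-dimethoxy-2,3-dihydro-4H-chromen-4-one F6. Hydrogenolysis with H2 and Pd/C in EtOAc–MeOH then removes the three benzyl groups under neutral conditions.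

## Further compounds

F1 | step 6 | racemic 6-(benzyloxy)-2-[2,3-bis(benzyloxy)-4-methoxyphenyl]-5,7-dimethoxy-2H-chromene-3-carbaldehyde | COc1ccc(C2Oc3cc(OC)c(OCc4ccccc4)c(OC)c3C=C2C=O)c(OCc2ccccc2)c1OCc1ccccc1
F2 | step 7 | (2R)-6-(benzyloxy)-2-[2,3-bis(benzyloxy)-4-methoxyphenyl]-5,7-dimethoxy-2H-chromene-3-carboxylic acid | COc1ccc([C@H]2Oc3cc(OC)c(OCc4ccccc4)c(OC)c3C=C2C(=O)O)c(OCc2ccccc2)c1OCc1ccccc1
F3 | step 7 | 2-thioxopyridin-1(2H)-yl (2R)-6-(benzyloxy)-2-[2,3-bis(benzyloxy)-4-methoxyphenyl]-5,7-dimethoxy-2H-chromene-3-carboxylate | COc1ccc([C@H]2Oc3cc(OC)c(OCc4ccccc4)c(OC)c3C=C2C(=O)ON2C=CC=CC2=S)c(OCc2ccccc2)c1OCc1ccccc1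
F4 | step 9 | (2R,3S,4S)-6-(benzyloxy)-2-[2,3-bis(benzyloxy)-4-methoxyphenyl]-3,4-epoxy-5,7-dimethoxy-3,4-dihydro-2H-chromene | COc1ccc([C@H]2Oc3cc(OC)c(OCc4ccccc4)c(OC)c3[C@@H]3O[C@H]23)c(OCc2ccccc2)c1OCc1ccccc1
F5 | step 10 | (2R,3S,4S)-6-(benzyloxy)-2-[2,3-bis(benzyloxy)-4-methoxyphenyl]-3,5,7-trimethoxy-3,4-dihydro-2H-chromen-4-ol | COc1ccc([C@H]2Oc3cc(OC)c(OCc4ccccc4)c(OC)c3[C@H](O)[C@@H]2OC)c(OCc2ccccc2)c1OCc1ccccc1
F6 | step 11 | (2R,3R)-6-(benzyloxy)-2-[2,3-bis(benzyloxy)-4-methoxyphenyl]-5-hydroxy-3,7-dimethoxy-2,3-dihydro-4H-chromen-4-one | COc1ccc([C@H]2Oc3cc(OC)c(OCc4ccccc4)c(O)c3C(=O)[C@@H]2OC)c(OCc2ccccc2)c1OCc1ccccc1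
A1 | alternative 1 | (2R,3S)-1-[2,3-bis(benzyloxy)-6-hydroxy-4-methoxyphenyl]-3-[2,3-bis(benzyloxy)-4-methoxyphenyl]-2-methoxy-3-(triisopropylsilyloxy)propan-1-one | COc1ccc([C@H](O[Si](C(C)C)(C(C)C)C(C)C)[C@@H](OC)C(=O)c2c(O)cc(OC)c(OCc3ccccc3)c2OCc2ccccc2)c(OCc2ccccc2)c1OCc1ccccc1
A2 | alternative 2 | (3R,4S)-4-[2,3-bis(benzyloxy)-4-methoxyphenyl]-3-methoxyoxetan-2-one | COc1ccc([C@@H]2OC(=O)[C@@H]2OC)c(OCc2ccccc2)c1OCc1ccccc1
A3 | alternative 3 | (E)-3-[2,3-bis(benzyloxy)-4-methoxyphenyl]-1-(2,6-dihydroxy-4-methoxyphenyl)prop-2-en-1-one | COc1cc(O)c(C(=O)/C=C/c2ccc(OC)c(OCc3ccccc3)c2OCc2ccccc2)c(O)c1
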